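C8 (prenyl, lavandulyl) of the carbocycle C4a–C5–C6–C7–C8–C8a lies para to enol oxygen O5, which sits between two fully substituted carbons, C6 (side chain) and C4a (acyl carbon of the chromanone ring). Cα, the CH(propyl) carbon on C6, can be tied to O7 as a six-membered lactone, which places propyl pseudoaxial and peri to O5.
Cuts, in retrosynthetic order: acid closed back onto O7 as an enol lactone; C8–CH2(prenyl), with prenyl returned to O5, which restores a benzene ring; H–C2/H–C3 (chromanone to chromone) and O5–prenyl; C6–Cα and O7–acyl (hex-2-enal); C8–CH2(lavandulyl) (alkylzinc plus aryl iodide); the pyranone ring (propiophenone plus acetic anhydride); the α-C–prenyl bond of the lavandulyl unit.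
Forward: the pyranone ring is closed on the purchased arene, lavandulyl is coupled to C8, and the lactone ring is annulated across C6/O7. O5 is then prenylated, the chromone is reduced to the cis-chromanone, the O5-to-C8 prenyl shift turns the benzene ring into the cyclohexadienone, and the lactone is opened last.
Stereochemistry: the lavandulyl centre comes from an oxazolidinone-controlled dienolate prenylation, Cα (R) from a chiral NHC, C2 (R) from the chiral ligand on copper hydride, and C3 (S) from kinetic protonation. C8 (R) is set by relay from Cα in the key step.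

Key step: step 14

Conventions: chromone locants (O1, C2, C3, C4, C4a, C5–C8, C8a) are kept up to the target. Lavandulyl = 5-methyl-2-(prop-1-en-2-yl)hex-4-en-1-yl. Its stereocentre keeps one spatial arrangement throughout. Its descriptor is S in the imide, alcohol, iodide and zinc reagent and R once its CH2 is bonded to the ring, purely through CIP priorities.
Assumption: the sense of induction of the two chiral catalysts (triazolium salt, bisphosphine) is inferred from their closest analogues. Both exist in either enantiomeric form, and the one that gives Cα (R) and C2 (R) is meant.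

Step 1
Reactants: 1 3-methylbut-2-enoyl chloride; 2 (S)-4-benzyloxazolidin-2-one
Product: 3 (S)-4-benzyl-3-(3-methylbut-2-enoyl)oxazolidin-2-one
Conditions: 2, n-BuLi, THF, −78 °C; then 1, −78 to 0 °C
Reagents that add atoms: none
Why: N-acylation of the lithiated oxazolidinone with an acid chloride is the standard entry to such imides, and working without an amine base avoids vinylketene formation and premature deconjugation.

Step 2
Reactants: 3 (S)-4-benzyl-3-(3-methylbut-2-enoyl)oxazolidin-2-one; 4 prenyl bromide
Product: 6 (S)-4-benzyl-3-[(2S)-5-methyl-2-(prop-1-en-2-yl)hex-4-enoyl]oxazolidin-2-one, via sodium Z-dienolate 5 (not isolated)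
Conditions: NaHMDS (1.05 equiv), THF, −78 °C; then 4, −78 to −40 °C
Reagents that add atoms: none
Why: γ-Deprotonation gives the chelated Z(O)-dienolate, which in this deconjugative auxiliary-controlled alkylation reacts at the α-carbon on the face away from the benzyl group and so sets the (S) centre that becomes the lavandulyl stereocentre.

Step 3
Reactants: 6 α-prenylated β,γ-unsaturated imide
Product: 7 (S)-lavandulol [(2S)-5-methyl-2-(prop-1-en-2-yl)hex-4-en-1-ol]
Conditions: LiBH4, H2O (1 equiv), Et2O, 0 °C
Reagents that add atoms: none
Why: Hydride reduction of the exocyclic imide carbonyl releases the primary alcohol and the auxiliary faster than the medium can reconjugate or epimerise the β,γ-unsaturated acyl unit, and the alkenes are inert to borohydride.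

Step 4
Reactants: 7 (S)-lavandulol
Product: 8 (S)-lavandulyl iodide [(3S)-3-(iodomethyl)-2,6-dimethylhepta-1,5-diene]
Conditions: I2, PPh3, imidazole, CH2Cl2, 0 °C, dark
Reagents that add atoms: iodine, II
Why: The Appel iodination displaces the activated primary oxygen by iodide under buffered conditions, so that neither the adjacent stereocentre nor the acid-sensitive alkenes are touched.

Step 5
Reactants: 9 2,4,6-trihydroxypropiophenone
Product: 10 5,7-diacetoxy-2,3-dimethylchromone
Conditions: Ac2O, NaOAc, reflux
Reagents that add atoms: acetic anhydride, CC(=O)OC(C)=O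
Why: In the Kostanecki–Robinson chromone synthesis O-acetylation, acyl transfer to the α-carbon of the propionyl group and cyclodehydration close the pyranone ring, the α-methyl group excludes 3-acetylation and the symmetry of the arene excludes regioisomers.

Step 6
Reactants: 10 5,7-diacetoxy-2,3-dimethylchromone
Product: 11 5,7-dihydroxy-2,3-dimethylchromone
Conditions: conc. HCl (cat.), MeOH, reflux
Reagents that add atoms: none
Why: Acid-catalysed transesterification removes both aryl acetates and avoids the attack at C2 with ring opening that hydroxide can cause on a chromone.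

Step 7
Reactants: 11 5,7-dihydroxy-2,3-dimethylchromone
Product: 12 5,7-bis(methoxymethoxy)-2,3-dimethylchromone
Conditions: NaH (2.2 equiv), MOMCl (2.5 equiv), DMF, 0 °C to rt
Reagents that add atoms: chloromethyl methyl ether, COCCl
Why: Full deprotonation allows Williamson-type acetal formation also at the 5-OH that is hydrogen-bonded to C4=O, and alkylation of both oxygens is what steers the next substitution to C8.

Step 8
Reactants: 12 5,7-bis(methoxymethoxy)-2,3-dimethylchromone
Product: 13 8-iodo-5,7-bis(methoxymethoxy)-2,3-dimethylchromone
Conditions: NIS, MeCN, 0 °C to rt, dark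
Reagents that add atoms: N-iodosuccinimide, O=C1CCC(=O)N1I
Why: In electrophilic iodination 5,7-dialkoxychromones without a free 5-OH react at C8, which is activated by O1, O7 and the para O5 and is less crowded than C6 between two acetal groups, while neutral NIS leaves the acetals intact.

Step 9
Reactants: 8 (S)-lavandulyl iodide; 13 8-iodo-5,7-bis(methoxymethoxy)-2,3-dimethylchromone
Product: 15 8-[(R)-lavandulyl]-5,7-bis(methoxymethoxy)-2,3-dimethylchromone, via lavandulylzinc iodide 14 (not isolated)
Conditions: 8, Zn dust, LiCl, THF, 35 °C; then 13, Pd(OAc)2 (3 mol %), SPhos (6 mol %), THF, 40 °C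
Reagents that add atoms: none
Why: Zinc inserts into the primary C–I bond without touching the stereocentre one carbon away, and the Negishi sp2–sp3 coupling with a bulky electron-rich biarylphosphine copes with the di-ortho-substituted iodide, outruns β-hydride elimination and tolerates the chromone carbonyl and the acetals.

Step 10
Reactants: 15 8-[(R)-lavandulyl]-5,7-bis(methoxymethoxy)-2,3-dimethylchromone
Product: 16 8-[(R)-lavandulyl]-5,7-dihydroxy-2,3-dimethylchromone
Conditions: p-TsOH·H2O (20 mol %), MeOH, 40 °C
Reagents that add atoms: none
Why: Acid-catalysed transacetalisation to methanol frees both phenols, and the levelled acidity of methanolic sulfonic acid should be too low to protonate the isopropenyl and prenyl double bonds, so that chroman closure by the neighbouring 7-OH is avoided.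

Step 11
Reactants: 16 8-[(R)-lavandulyl]-5,7-dihydroxy-2,3-dimethylchromone; 17 (E)-hex-2-enal
Product: 18 5-hydroxy-8-[(R)-lavandulyl]-2,3-dimethylchromone bridged by the lactone C6–CαH(propyl)–CH2–C(=O)–O7 with Cα (R)
Conditions: aminoindanol-derived N-mesityl-1,2,4-triazolium chloride (10 mol %), DBU (15 mol %), 3,3',5,5'-tetra-tert-butyldiphenoquinone (1.1 equiv), 4 Å MS, toluene, rt
Reagents that add atoms: none
Why: In this oxidative NHC [3+3] annulation, known for 2-naphthols and other stable enols, the enal is oxidised on the carbene to the α,β-unsaturated acyl azolium, C6 as the only free arene carbon adds in Michael fashion on the face left open by the chiral carbene to set Cα (R), and acyl transfer to the acidic non-chelated O7 closes the lactone, any O7-enoate formed first being an active ester that can re-enter the cycle.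

Step 12
Reactants: 18 lactone-fused chromone with free 5-OH; 4 prenyl bromide
Product: 19 5-O-prenyl ether of the lactone-fused chromone
Conditions: 4 (1.3 equiv), Cs2CO3 (1.2 equiv), 4 Å MS, MeCN, rt
Reagents that add atoms: none
Why: Williamson alkylation of the only free phenol in a polar aprotic medium takes place at oxygen, the dry hydroxide-free conditions keep the aryl lactone closed, a direct acyl shift from O7 to O5 is impossible across planar C6, and room temperature is too low for rearrangement.

Step 13
Reactants: 19 5-O-prenyl ether of the lactone-fused chromone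
Product: 21 5-O-prenyl ether of the lactone-fused (2R,3S)-cis-2,3-dimethylchroman-4-one, via silyl enol ether 20 (not isolated)
Conditions: Cu(OAc)2·H2O (5 mol %), DTBM-SEGPHOS (5.5 mol %, the antipode that furnishes 2R), (EtO)2MeSiH (2.5 equiv), toluene, 0 °C to rt; then AcOH–THF–H2O, −20 to 0 °C
Reagents that add atoms: none
Why: Ligand-controlled copper hydride conjugate reduction, known for chromones, delivers hydride to one face of C2 (R) and ignores the isolated alkenes, the allyl aryl ether and the lactone, the product stays masked as silyl enol ether 20 so that the ketone is not reduced further, and cold protonation occurs anti to the 2-methyl group, held pseudoaxial by allylic strain with the 3-methyl group, which gives C3 (S) and the cis relation.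

Step 14
Reactants: 21 5-O-prenyl ether of the lactone-fused cis-chromanone
Product: 23 dearomatised enol lactone with quaternary C8 (R) bearing prenyl plus lavandulyl, via ortho-dienone 22 (not isolated)
Conditions: Eu(fod)3 (10 mol %), PhCl, 80 °C, Ar, dry, dark
Reagents that add atoms: none
Why: Proposed new method: Eu(III) bound between the C4 carbonyl and O5 weakens the O5–CH2 bond, a first chair-like [3,3] shift (ortho-Claisen) places the allyl unit as a 1,1-dimethylallyl group on blocked C6 (22; the path over blocked C4a is equivalent), and since neither ortho-dienone can enolise, a second [3,3] shift (Cope) across C7=C8 (or C8a=C8) forms the bond from the prenyl CH2 to C8 and leaves the cross-conjugated dienone 23. The closest known reaction type is the europium-catalysed Claisen–Cope (para-Claisen) rearrangement of 5-O-prenyl flavonoids to 8-prenyl flavonoids; new here are a para carbon that already carries an alkyl group, so that the ring cannot rearomatise, and the relay of configuration across the ring. No ring is closed: the two six-membered transition states only relocate the allyl unit, and the benzene ring itself becomes the cyclohexadienone. The one new stereocentre that persists, C8 (R), is controlled by Cα: peri strain with O5 keeps propyl pseudoaxial on one face of the lactone-clamped arene, the pseudoaxial methyl group of the cis-chromanone lies on that same face, the O5–CH2 bond of the di-ortho-substituted ether therefore stands on the other face, and because both shifts are suprafacial prenyl reaches C8 anti to propyl, which is the arrangement of the target. The step needs face selectivity under kinetic control and a product not far above the ether in energy; the rigid lactone and the low temperature allowed by the catalyst serve the first need, the phloroglucinol-type oxygenation, which makes 23 a vinylogous ester (O1–C8a=C4a–C5=O) conjugated with the C4 carbonyl, and the irreversible opening of the enol lactone in step 15 serve the second. Ionisation of the ether with loss of isoprene is held back by the non-polar, acid-free medium.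

Step 15
Reactants: 23 dearomatised enol lactone
Product: 25 CNP0266113.2 [(3R)-3-{(2R,3S,8R)-5-hydroxy-2,3-dimethyl-8-(3-methylbut-2-en-1-yl)-8-[(R)-lavandulyl]-4,7-dioxo-3,4,7,8-tetrahydro-2H-chromen-6-yl}hexanoic acid], via dilithium salt 24 (not isolated)
Conditions: LiOH (2.2 equiv), THF–H2O, 0 °C; then 1 M HCl to pH 3, 0 °C
Reagents that add atoms: lithium hydroxide, [Li+].[OH-]
Why: The enol lactone is a vinylogous anhydride and should be saponified within minutes in the cold, the resulting delocalised dianion resists enolisation at C3 and retro-oxa-Michael opening, and acidification gives the acid with the ring as the tautomer whose 5-OH is chelated to C4=O.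

Compound list
1 | 3-methylbut-2-enoyl chloride | CC(C)=CC(=O)Cl | starting material
2 | (S)-4-benzyloxazolidin-2-one | O=C1N[C@@H](Cc2ccccc2)CO1 | starting material
3 | (S)-4-benzyl-3-(3-methylbut-2-enoyl)oxazolidin-2-one | CC(C)=CC(=O)N1[C@@H](Cc2ccccc2)COC1=O | intermediate
4 | prenyl bromide (1-bromo-3-methylbut-2-ene) | CC(C)=CCBr | starting material
5 | sodium Z-dienolate of 3 (not isolated) | C=C(C)/C=C(\[O-])N1[C@@H](Cc2ccccc2)COC1=O.[Na+] | intermediate
6 | (S)-4-benzyl-3-[(2S)-5-methyl-2-(prop-1-en-2-yl)hex-4-enoyl]oxazolidin-2-one | C=C(C)[C@H](CC=C(C)C)C(=O)N1[C@@H](Cc2ccccc2)COC1=O | intermediate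
7 | (S)-lavandulol | C=C(C)[C@H](CC=C(C)C)CO | intermediate
8 | (S)-lavandulyl iodide | C=C(C)[C@H](CC=C(C)C)CI | intermediate
9 | 2,4,6-trihydroxypropiophenone | CCC(=O)c1c(O)cc(O)cc1O | starting material
10 | 5,7-diacetoxy-2,3-dimethylchromone | CC(=O)Oc1cc(OC(C)=O)c2c(c1)oc(C)c(C)c2=O | intermediate
11 | 5,7-dihydroxy-2,3-dimethylchromone | Cc1oc2cc(O)cc(O)c2c(=O)c1C | intermediate
12 | 5,7-bis(methoxymethoxy)-2,3-dimethylchromone | COCOc1cc(OCOC)c2c(c1)oc(C)c(C)c2=O | intermediate
13 | 8-iodo-5,7-bis(methoxymethoxy)-2,3-dimethylchromone | COCOc1cc(OCOC)c2c(c1I)oc(C)c(C)c2=O | intermediate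
14 | (S)-lavandulylzinc iodide (not isolated) | C=C(C)[C@H](CC=C(C)C)C[Zn]I | intermediate
15 | 8-[(R)-lavandulyl]-5,7-bis(methoxymethoxy)-2,3-dimethylchromone | C=C(C)[C@H](CC=C(C)C)Cc1c(OCOC)cc(OCOC)c2c1oc(C)c(C)c2=O | intermediate
16 | 8-[(R)-lavandulyl]-5,7-dihydroxy-2,3-dimethylchromone | C=C(C)[C@H](CC=C(C)C)Cc1c(O)cc(O)c2c1oc(C)c(C)c2=O | intermediate
17 | (E)-hex-2-enal | CCC/C=C/C=O | starting material
18 | lactone-fused chromone with free chelated 5-OH, Cα (R) | C=C(C)[C@H](CC=C(C)C)Cc1c4OC(=O)C[C@@H](CCC)c4c(O)c2c1oc(C)c(C)c2=O | intermediate
19 | 5-O-prenyl ether of 18 | C=C(C)[C@H](CC=C(C)C)Cc1c4OC(=O)C[C@@H](CCC)c4c(OCC=C(C)C)c2c1oc(C)c(C)c2=O | intermediate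
20 | (2R)-C4 diethoxy(methyl)silyl enol ether from 19 (not isolated) | C=C(C)[C@H](CC=C(C)C)Cc1c4OC(=O)C[C@@H](CCC)c4c(OCC=C(C)C)c2c1O[C@H](C)C(C)=C2O[Si](C)(OCC)OCC | intermediate
21 | 5-O-prenyl ether of the lactone-fused (2R,3S)-cis-chromanone | C=C(C)[C@H](CC=C(C)C)Cc1c4OC(=O)C[C@@H](CCC)c4c(OCC=C(C)C)c2c1O[C@H](C)[C@H](C)C2=O | intermediate
22 | (6S)-6-(2-methylbut-3-en-2-yl) ortho-dienone, allyl unit anti to propyl (not isolated) | C=C(C)[C@H](CC=C(C)C)CC1=C3OC(=O)C[C@@H](CCC)[C@@]3(C(C)(C)C=C)C(=O)C2=C1O[C@H](C)[C@H](C)C2=O | intermediate
23 | (8R)-dearomatised enol lactone with quaternary C8 | C=C(C)[C@H](CC=C(C)C)C[C@@]1(CC=C(C)C)C3=C([C@H](CCC)CC(=O)O3)C(=O)C2=C1O[C@H](C)[C@H](C)C2=O | intermediate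
24 | dilithium enolate carboxylate of 25 (not isolated) | [Li+].[Li+].C=C(C)[C@H](CC=C(C)C)C[C@@]1(CC=C(C)C)C([O-])=C([C@H](CCC)CC(=O)[O-])C(=O)C2=C1O[C@H](C)[C@H](C)C2=O | intermediate
25 | CNP0266113.2 | C=C(C)[C@H](CC=C(C)C)C[C@@]1(CC=C(C)C)C(=O)C([C@H](CCC)CC(=O)O)=C(O)C2=C1O[C@H](C)[C@H](C)C2=O | target

Total number of steps: 15. Longest linear sequence: 11 steps (steps 1–4 and 9–15; the chromone branch, steps 5–15, is equally long).

Steps most likely to fail

**Step 14 (the new method).**
- What may go wrong: the equilibrium between ether, ortho-dienones and para-dienone may stay on the aromatic side. The O5–CH2 bond may ionise, with loss of the C5 unit as isoprene. The two ring faces may be poorly distinguished. Long heating with a Lewis acid may epimerise C3.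
- Fallback: base-mediated alkylative dearomatisation of a 3,5-dialkylated acylphloroglucinol with prenyl bromide. This is the known way to gem-dialkylated cyclohexadienones of the hop β-acid type.
- The fallback sets out from 18. Conjugate reduction and cold protonation as in step 13 (the phenol is silylated in passing and freed on work-up) should give the free-phenol lactone-fused cis-chromanone F1.
- Aqueous KOH at 0 °C opens the lactone to the potassium salt of the 5,7-dihydroxy acid F2. Compound 4, added to the same cold solution, alkylates the polyanion at C8, the less hindered of the two alkyl-bearing ring carbons.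
- Acidification comes back to the route at 25. Face control by the lactone is given up, so a separation of diastereomers at the last stage has to be accepted.

**Step 11.**
- What may go wrong: acyl transfer to O7 may outrun C–C bond formation. The ring may close on O5 instead of O7. The faces of the β-alkyl acyl azolium may be poorly differentiated. The oxidant may attack the electron-rich phenol.
- Fallback: ring construction is separated from stereocontrol, setting out from 16.
- Esterification of the more acidic, non-chelated 7-OH with hex-2-ynoic acid (DCC, DMAP) gives the 7-O-hex-2-ynoate F3.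
- Gold(I)-catalysed 6-endo hydroarylation at C6 gives the 4-propylcoumarin-fused chromone F4.
- Ligand-controlled copper hydride conjugate reduction of the trisubstituted coumarin double bond, which is more reactive than the tetrasubstituted chromone double bond, sets Cα and comes back to the route at 18.

**Step 13.**
- What may go wrong: hydride transfer to the tetrasubstituted C2=C3 bond may stall, ligand control may be weak, and C3 may epimerise during or after protonation.
- Fallback: both centres are set while no other alkene is present, setting out from 12.
- Hydrogenation over a chiral rhodium or ruthenium bisphosphine catalyst (syn addition of H2, hence cis) gives (2R,3S)-5,7-bis(methoxymethoxy)-2,3-dimethylchroman-4-one F5.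
- F5 is then carried through the operations of steps 8 to 12: iodination to the 8-iodochromanone F6, coupling with 14 to the 8-lavandulyl bis-acetal chromanone F7, and acetal cleavage to the 8-lavandulyl-5,7-dihydroxychromanone F8. Annulation with 17 then gives the free-phenol lactone-fused cis-chromanone F1.
- O-prenylation of F1 with 4 comes back to the route at 21. Exposure of the cis pair to acid and base then has to be kept short in every one of these operations.

Further compounds
F1 | step 14 | free-phenol lactone-fused (2R,3S)-cis-chromanone | C=C(C)[C@H](CC=C(C)C)Cc1c4OC(=O)C[C@@H](CCC)c4c(O)c2c1O[C@H](C)[C@H](C)C2=O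
F2 | step 14 | (3R)-3-{(2R,3S)-5,7-dihydroxy-8-[(R)-lavandulyl]-2,3-dimethyl-4-oxochroman-6-yl}hexanoic acid (handled as its potassium salt) | C=C(C)[C@H](CC=C(C)C)Cc1c(O)c([C@H](CCC)CC(=O)O)c(O)c2c1O[C@H](C)[C@H](C)C2=O
F3 | step 11 | 7-O-hex-2-ynoate of 16 | C=C(C)[C@H](CC=C(C)C)Cc1c(OC(=O)C#CCCC)cc(O)c2c1oc(C)c(C)c2=O
F4 | step 11 | 4-propylcoumarin-fused chromone with free 5-OH | C=C(C)[C@H](CC=C(C)C)Cc1c4OC(=O)C=C(CCC)c4c(O)c2c1oc(C)c(C)c2=O
F5 | step 13 | (2R,3S)-5,7-bis(methoxymethoxy)-2,3-dimethylchroman-4-one | COCOc1cc(OCOC)c2c(c1)O[C@H](C)[C@H](C)C2=O
F6 | step 13 | (2R,3S)-8-iodo-5,7-bis(methoxymethoxy)-2,3-dimethylchroman-4-one | COCOc1cc(OCOC)c2c(c1I)O[C@H](C)[C@H](C)C2=O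
F7 | step 13 | (2R,3S)-8-[(R)-lavandulyl]-5,7-bis(methoxymethoxy)-2,3-dimethylchroman-4-one | C=C(C)[C@H](CC=C(C)C)Cc1c(OCOC)cc(OCOC)c2c1O[C@H](C)[C@H](C)C2=O
F8 | step 13 | (2R,3S)-8-[(R)-lavandulyl]-5,7-dihydroxy-2,3-dimethylchroman-4-one | C=C(C)[C@H](CC=C(C)C)Cc1c(O)cc(O)c2c1O[C@H](C)[C@H](C)C2=O
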